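**Plan**
- Cuts: the two phenol O–H bonds are masked as MOM ethers. The Cβ–H bond is traced back to Cβ–Br and then to the Cβ–O bond of a trans oxirane. Removing both oxirane C–O bonds leaves an E chalcone.
- The chalcone is cut at Cα=Cβ (aldol condensation of a ring A acetophenone with 4-anisaldehyde, ring B). Ring A is cut at C1'–acetyl and C5'–prenyl, back to the two C–Br bonds of 4,6-dibromoresorcinol.
- Forward order: ring A is protected, prenylated and acetylated, and the C3 chain is joined to ring B. The oxirane, the only ring made, is closed and then opened at Cβ. Cβ is reduced to CH2 and the phenols are released.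
- Enabling feature: the unit ring A–C(=O)–Cα(OH)–CβH2–ring B is a chalcone enone with oxygen added at Cα. In the chalcone, Cα=Cβ is the only alkene conjugated to C=O. The C5' prenyl C=C on ring A is electron rich and does not react with a peroxide anion.
- Stereochemistry: the single stereocentre, Cα (S), comes from enantioface selection by the poly-D-leucine helix in the epoxidation. Its C–O bond is never broken afterwards, and the Cβ centre made with it is erased.

Key step: step 5

Locants: chalcone numbering is used. Ring A is the aroyl (resorcinol) ring with primed numbers, ring B is the anisyl ring, Cα lies next to C=O, and Cβ is benzylic.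

Assumption: poly-D-leucine (polymerisation of D-leucine N-carboxyanhydride started by 1,3-diaminopropane) is treated as an available catalyst, and its preparation is not counted as a step.

**Step 1**
Reactants: 1 4,6-dibromoresorcinol
Product: 2 1,5-dibromo-2,4-bis(methoxymethoxy)benzene
Conditions: MOMCl (2.5 equiv), iPr2NEt (3 equiv), CH2Cl2, 0 °C → rt
Reagents that add atoms: chloromethyl methyl ether (MOMCl), COCCl
Why: Williamson-type O-alkylation of both acidic bromophenol hydroxyls with the reactive α-chloro ether under amine base is routine, and the resulting acetals tolerate organolithiums, hydroxide and peroxide and later stabilise the ortho-lithio species by chelation.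

**Step 2**
Reactants: 2 1,5-dibromo-2,4-bis(methoxymethoxy)benzene; 3 prenyl bromide (1-bromo-3-methylbut-2-ene)
Product: 5 1-bromo-2,4-bis(methoxymethoxy)-5-(3-methylbut-2-en-1-yl)benzene, via monolithiated arene 4 (not isolated)
Conditions: n-BuLi (1.0 equiv), THF, −78 °C; then 3, −78 °C → rt
Reagents that add atoms: none
Why: Bromine–lithium exchange with one equivalent of n-BuLi at −78 °C outruns deprotonation and stops at 4 because a second exchange would build a dianion, and the MOM-chelated aryllithium then displaces the primary allylic bromide of 3 by SN2 alkylation at its unhindered CH2 terminus.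

**Step 3**
Reactants: 5 1-bromo-2,4-bis(methoxymethoxy)-5-(3-methylbut-2-en-1-yl)benzene; 6 N-methoxy-N-methylacetamide
Product: 9 1-[2,4-bis(methoxymethoxy)-5-(3-methylbut-2-en-1-yl)phenyl]ethan-1-one, via aryllithium 7 (not isolated), via lithium hemiaminal adduct 8 (not isolated)
Conditions: n-BuLi (1.05 equiv), THF, −78 °C; then 6, −78 → 0 °C; H2O quench
Reagents that add atoms: none
Why: A second bromine–lithium exchange followed by a Weinreb ketone synthesis places the acetyl group exactly at the former C–Br carbon, since the N-methoxy chelate 8 lasts until the quench and so excludes double addition, and at −78 °C the ArCH2–CH= protons of the prenyl group are not removed.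

**Step 4**
Reactants: 9 1-[2,4-bis(methoxymethoxy)-5-(3-methylbut-2-en-1-yl)phenyl]ethan-1-one; 10 4-anisaldehyde
Product: 12 (E)-1-[2,4-bis(methoxymethoxy)-5-(3-methylbut-2-en-1-yl)phenyl]-3-(4-methoxyphenyl)prop-2-en-1-one, via racemic aldol adduct 11 (not isolated)
Conditions: KOH, EtOH/H2O, rt
Reagents that add atoms: none
Why: In this Claisen–Schmidt condensation only 9 can enolise and only 10 can accept, aldol 11 loses water by E1cB, conjugation with both rings makes the E enone the thermodynamic product, and MOM ethers and the prenyl group are inert to hydroxide.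

**Step 5**
Reactants: 12 (E)-2',4'-bis(methoxymethoxy)-4-methoxy-5'-prenylchalcone
Product: 14 [(2S,3R)-3-(4-methoxyphenyl)oxiran-2-yl][2,4-bis(methoxymethoxy)-5-(3-methylbut-2-en-1-yl)phenyl]methanone (αS,βR-trans epoxide), via beta-hydroperoxy enolate 13 (not isolated)
Conditions: poly-D-leucine, urea·H2O2, DBU, THF, rt; peptide filtered off
Reagents that add atoms: urea–hydrogen peroxide adduct, NC(N)=O.OO
Why: DBU frees HOO− from urea·H2O2, and the anion attacks Cβ of the s-cis enone while the carbonyl oxygen is hydrogen-bonded to the free N–H groups at the N-terminus of the α-helical peptide, which gives peroxy enolate 13 and the Cβ–O bond. Cα of 13 then attacks the peroxide oxygen bound to Cβ and expels hydroxide in a 3-exo-tet closure that forms the Cα–O bond and the oxirane. This is the Juliá–Colonna form of the Weitz–Scheffer nucleophilic epoxidation, for which E chalcones, 2'-alkoxymethoxy ones included, are the standard substrates. The helix built from D residues exposes the enone face that gives βR on addition and αS on closure (the L polymer gives the mirror image, αR,βS), and the trans relation follows from the E alkene because 13 closes from the rotamer that keeps aroyl and anisyl groups apart. The step needs enone-over-prenyl chemoselectivity, which is secured because only Cα=Cβ is conjugated to the ketone and therefore electrophilic, whereas the trisubstituted C5' alkene offers a peroxide anion nothing to add to. The acetals are inert to this weakly basic, non-aqueous medium, and the masked 2'-oxygen cannot cyclise onto the enone or the oxirane.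

**Step 6**
Reactants: 14 (αS,βR)-trans chalcone epoxide
Product: 15 (2R,3S)-3-bromo-2-hydroxy-1-[2,4-bis(methoxymethoxy)-5-(3-methylbut-2-en-1-yl)phenyl]-3-(4-methoxyphenyl)propan-1-one
Conditions: LiBr (3 equiv), AcOH (2 equiv), THF, 0 °C → rt; aqueous wash, no chromatography
Reagents that add atoms: lithium bromide, [Li+].[Br-]
Why: In this acid-assisted halohydrin opening of an aryl epoxy ketone the p-anisyl ring stabilises positive charge at Cβ while the acyl group disfavours it at Cα, so bromide enters at Cβ (mainly with inversion, at a centre erased in step 7), the unbroken Cα–O bond keeps its geometry (the descriptor becomes R only because CHBr now outranks C=O), and a buffered, non-chelating bromide source instead of a magnesium or boron Lewis acid keeps the 2'-MOM acetal in place, so that no free phenol can close onto Cβ.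

**Step 7**
Reactants: 15 (2R,3S)-bromohydrin
Product: 16 (2S)-2-hydroxy-1-[2,4-bis(methoxymethoxy)-5-(3-methylbut-2-en-1-yl)phenyl]-3-(4-methoxyphenyl)propan-1-one
Conditions: Bu3SnH (1.3 equiv), Et3B (cat.), air, PhMe, −40 → 0 °C
Reagents that add atoms: none
Why: In this radical chain hydrodebromination the weak secondary benzylic C–Br bond is the only site from which tin radicals abstract, hydrogen transfer from Sn–H turns Cβ into CH2, and the neutral, cold medium suppresses loss of HBr and leaves the Cα carbinol, the ketone, the acetals and the remote prenyl alkene (too far away for a favourable cyclisation) untouched.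

**Step 8**
Reactants: 16 (2S)-bis-MOM α-hydroxydihydrochalcone
Product: 17 Lespeflorin C2, (2S)-1-[2,4-dihydroxy-5-(3-methylbut-2-en-1-yl)phenyl]-2-hydroxy-3-(4-methoxyphenyl)propan-1-one
Conditions: polystyrenesulfonic acid resin (H+ form), MeOH, 40 °C; resin filtered off before concentration
Reagents that add atoms: none
Why: Acid-catalysed transacetalisation of aryl MOM ethers with methanol is the standard way to release prenylated phenols, it runs under conditions too mild to protonate the prenyl alkene (chroman closure) or to enolise the α-ketol, and removing the acid by filtration before concentration should preserve the S centre.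

**Compound list**
1 | 4,6-dibromoresorcinol | Oc1cc(O)c(Br)cc1Br | starting material
2 | 1,5-dibromo-2,4-bis(methoxymethoxy)benzene | COCOc1cc(OCOC)c(Br)cc1Br | intermediate
3 | prenyl bromide (1-bromo-3-methylbut-2-ene) | CC(C)=CCBr | starting material
4 | [5-bromo-2,4-bis(methoxymethoxy)phenyl]lithium (not isolated) | [Li]c1cc(Br)c(OCOC)cc1OCOC | intermediate
5 | 1-bromo-2,4-bis(methoxymethoxy)-5-(3-methylbut-2-en-1-yl)benzene | COCOc1cc(OCOC)c(CC=C(C)C)cc1Br | intermediate
6 | N-methoxy-N-methylacetamide | CON(C)C(C)=O | starting material
7 | [2,4-bis(methoxymethoxy)-5-(3-methylbut-2-en-1-yl)phenyl]lithium (not isolated) | [Li]c1cc(CC=C(C)C)c(OCOC)cc1OCOC | intermediate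
8 | lithium 1-[2,4-bis(methoxymethoxy)-5-(3-methylbut-2-en-1-yl)phenyl]-1-[methoxy(methyl)amino]ethan-1-olate, racemic tetrahedral adduct (not isolated) | [Li+].CC([O-])(N(C)OC)c1cc(CC=C(C)C)c(OCOC)cc1OCOC | intermediate
9 | 1-[2,4-bis(methoxymethoxy)-5-(3-methylbut-2-en-1-yl)phenyl]ethan-1-one | CC(=O)c1cc(CC=C(C)C)c(OCOC)cc1OCOC | intermediate
10 | 4-anisaldehyde | COc1ccc(C=O)cc1 | starting material
11 | racemic 3-hydroxy-1-[2,4-bis(methoxymethoxy)-5-(3-methylbut-2-en-1-yl)phenyl]-3-(4-methoxyphenyl)propan-1-one (not isolated) | COc1ccc(C(O)CC(=O)c2cc(CC=C(C)C)c(OCOC)cc2OCOC)cc1 | intermediate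
12 | (E)-2',4'-bis(methoxymethoxy)-4-methoxy-5'-prenylchalcone | COc1ccc(/C=C/C(=O)c2cc(CC=C(C)C)c(OCOC)cc2OCOC)cc1 | intermediate
13 | DBU-H+ salt of (1Z,3S)-3-hydroperoxy-1-[2,4-bis(methoxymethoxy)-5-(3-methylbut-2-en-1-yl)phenyl]-3-(4-methoxyphenyl)prop-1-en-1-olate; the Cβ–O bond has the geometry that is βR in 14 (not isolated) | COc1ccc([C@@H](OO)/C=C(\[O-])c2cc(CC=C(C)C)c(OCOC)cc2OCOC)cc1.C1CCC2=[NH+]CCCN2CC1 | intermediate
14 | [(2S,3R)-3-(4-methoxyphenyl)oxiran-2-yl][2,4-bis(methoxymethoxy)-5-(3-methylbut-2-en-1-yl)phenyl]methanone, trans | COc1ccc([C@H]2O[C@@H]2C(=O)c3cc(CC=C(C)C)c(OCOC)cc3OCOC)cc1 | intermediate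
15 | (2R,3S)-3-bromo-2-hydroxy-1-[2,4-bis(methoxymethoxy)-5-(3-methylbut-2-en-1-yl)phenyl]-3-(4-methoxyphenyl)propan-1-one, drawn as the inversion product; the Cβ epimer serves equally | COc1ccc([C@H](Br)[C@H](O)C(=O)c2cc(CC=C(C)C)c(OCOC)cc2OCOC)cc1 | intermediate
16 | (2S)-2-hydroxy-1-[2,4-bis(methoxymethoxy)-5-(3-methylbut-2-en-1-yl)phenyl]-3-(4-methoxyphenyl)propan-1-one | COc1ccc(C[C@H](O)C(=O)c2cc(CC=C(C)C)c(OCOC)cc2OCOC)cc1 | intermediate
17 | Lespeflorin C2, (2S)-1-[2,4-dihydroxy-5-(3-methylbut-2-en-1-yl)phenyl]-2-hydroxy-3-(4-methoxyphenyl)propan-1-one | COc1ccc(C[C@H](O)C(=O)c2cc(CC=C(C)C)c(O)cc2O)cc1 | target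

Total step count: 8
Longest linear sequence: 8 steps (from 1 to 17)

**Steps most likely to fail**

**Step 6.** Ionisation at Cβ may outrun capture by bromide. That would open the way to aroyl migration, to capture by acetate, or to loss of the ortho acetal followed by ring closure through the freed phenol. The benzylic halide may also decompose on handling.

The fallback sets out from epoxide 14 and opens the oxirane at Cβ with sulfur instead of halogen, in the manner of the thiolysis of 3-(4-methoxyphenyl)glycidates. PhSH with catalytic LiClO4 in MeCN at rt should give the chromatographically stable (2R,3S)-2-hydroxy-3-(phenylsulfanyl)-1-[2,4-bis(methoxymethoxy)-5-(3-methylbut-2-en-1-yl)phenyl]-3-(4-methoxyphenyl)propan-1-one F1; either Cβ epimer serves. Radical desulfurisation with Bu3SnH and AIBN in refluxing toluene then cleaves the benzylic C–S bond and comes back to the route at 16. Steps 6 and 7 are both replaced.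

**Step 5.** The donor-rich, ortho-substituted enone may take up hydroperoxide sluggishly, and peptide-free background epoxidation would then erode the enantioface selection. A modest shortfall could be met by recrystallising 14 or 16.

The fallback sets out from chalcone 12 and places the oxygen on Cα by enolate chemistry instead of enone chemistry.
- Conjugate reduction with [(Ph3P)CuH]6 in wet toluene at rt, which leaves the isolated prenyl alkene alone, gives 1-[2,4-bis(methoxymethoxy)-5-(3-methylbut-2-en-1-yl)phenyl]-3-(4-methoxyphenyl)propan-1-one F2.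
- NaN(SiMe3)2 in THF at −78 °C converts it into the sodium (Z)-enolate F3.
- Oxygen transfer from (+)-(camphorylsulfonyl)oxaziridine (Davis oxidation), followed by an AcOH quench, rejoins the route at 16. This enantiomer of the reagent is expected to give S by analogy with Z enolates of alkyl aryl ketones, and the antipode is equally available.

At this temperature the oxaziridine reacts with the enolate and not with the prenyl alkene.

**Step 2.** Three processes may spoil the alkylation: incomplete or double halogen–lithium exchange, halogen–metal exchange between the aryllithium and the allylic bromide with Wurtz-type coupling, and attack at the tertiary allyl terminus.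

The fallback sets out from 2, reverses the order of the two C–C bond formations, and brings in the prenyl group by cross-coupling. Aryllithium 4 is trapped with amide 6. Through lithium 1-[5-bromo-2,4-bis(methoxymethoxy)phenyl]-1-[methoxy(methyl)amino]ethan-1-olate F4 and a water quench, this gives 1-[5-bromo-2,4-bis(methoxymethoxy)phenyl]ethan-1-one F5. A Stille coupling with tributyl(3-methylbut-2-en-1-yl)stannane and Pd(PPh3)4 in DMF at 90 °C then attaches the prenyl group at C5' and comes back to the route at ketone 9. Steps 2 and 3 are both replaced.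

**Further compounds**
F1 | step 6 | (2R,3S)-2-hydroxy-3-(phenylsulfanyl)-1-[2,4-bis(methoxymethoxy)-5-(3-methylbut-2-en-1-yl)phenyl]-3-(4-methoxyphenyl)propan-1-one | COc1ccc([C@H](Sc3ccccc3)[C@H](O)C(=O)c2cc(CC=C(C)C)c(OCOC)cc2OCOC)cc1
F2 | step 5 | 1-[2,4-bis(methoxymethoxy)-5-(3-methylbut-2-en-1-yl)phenyl]-3-(4-methoxyphenyl)propan-1-one | COc1ccc(CCC(=O)c2cc(CC=C(C)C)c(OCOC)cc2OCOC)cc1
F3 | step 5 | sodium (Z)-1-[2,4-bis(methoxymethoxy)-5-(3-methylbut-2-en-1-yl)phenyl]-3-(4-methoxyphenyl)prop-1-en-1-olate | [Na+].COc1ccc(C/C=C(\[O-])c2cc(CC=C(C)C)c(OCOC)cc2OCOC)cc1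
F4 | step 2 | lithium 1-[5-bromo-2,4-bis(methoxymethoxy)phenyl]-1-[methoxy(methyl)amino]ethan-1-olate (racemic) | [Li+].CC([O-])(N(C)OC)c1cc(Br)c(OCOC)cc1OCOC
F5 | step 2 | 1-[5-bromo-2,4-bis(methoxymethoxy)phenyl]ethan-1-one | CC(=O)c1cc(Br)c(OCOC)cc1OCOC
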